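**Assumption:** (−)-Epicatechin, (+)-catechin and 3,4,5-tris(benzyloxy)benzoic acid are taken as commercial materials. Flavan numbering is O1, C2–C4, C4a, C5–C8, C8a; α is the face of the C2 aryl and 3-O-galloyl groups of an epicatechin gallate (ECG) unit, and 4β is trans to both. Bn = benzyl, DCC = N,N′-dicyclohexylcarbodiimide, DMAP = 4-dimethylaminopyridine, DTBMP = 2,6-di-tert-butyl-4-methylpyridine.

## Retrosynthetic overview

1. Target 15 comes from global hydrogenolysis (18 OBn, 2 C8–Br) of protected trimer 14. No ring is formed in the route: all three chroman units are bought (2 × epicatechin, 1 × catechin) and both galloyl groups come from acid 4.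
2. 14 comes from the C4(middle)–C8(catechin) bond, made last by Friedel–Crafts alkylation of tetra-O-benzylcatechin 12 with the dimeric 4-(2-ethoxyethoxy) electrophile 10.
3. 10 comes from the C4(upper)–C6(middle) bond, made first by anodic DDQ-mediated C–H/C–H coupling of C4–H donor 5 with 8. The C8 bromine leaves C6 as the only free A-ring position of 8.
4. 5 and 8 both come from 8-bromo-tetra-O-benzylepicatechin 3: galloylation gives 5; DDQ/2-ethoxyethanol at C4 followed by galloylation gives 8. Putting the C4 leaving group on the 3-OH monomer avoids C–H oxidation of the dimer and orthoester formation at a participating ester.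
5. C2/C3 come from epicatechin and catechin. Both interflavan C4 centres are set trans to the α-3-O-galloyl group through a cis-fused acyloxonium ion.

## Route

**Step 1**
Reactants: 1 (−)-epicatechin
Product: 2 5,7,3′,4′-tetra-O-benzyl-(−)-epicatechin (3-OH free)
Conditions: BnBr (4.4 equiv), K2CO3 (5 equiv), DMF, Ar, 0 °C → rt
Reagents that add atoms: benzyl bromide (BrCc1ccccc1)
Why: Williamson O-benzylation; K2CO3 deprotonates only the four phenols, so the secondary 3-OH stays free and C2/C3 are untouched.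

**Step 2**
Reactants: 2 5,7,3′,4′-tetra-O-benzyl-(−)-epicatechin
Product: 3 8-bromo-5,7,3′,4′-tetra-O-benzyl-(−)-epicatechin
Conditions: NBS (1.0 equiv), CH2Cl2, −78 → 0 °C
Reagents that add atoms: N-bromosuccinimide (O=C1CCC(=O)N1Br)
Why: Electrophilic aromatic bromination of the phloroglucinol-type A ring, which in benzylated flavan-3-ols is C8-selective; the catechol B ring is far less reactive.

**Step 3**
Reactants: 3 8-bromo-5,7,3′,4′-tetra-O-benzyl-(−)-epicatechin; 4 3,4,5-tris(benzyloxy)benzoic acid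
Product: 5 C8-bromo-hepta-O-benzyl-ECG
Conditions: DCC (1.5 equiv), DMAP (0.2 equiv), CH2Cl2, 0 °C → rt
Reagents that add atoms: none
Why: Steglich esterification of the only free hydroxyl (3-OH) with the benzylated gallic acid; the neutral conditions leave the aryl bromide and C2/C3 untouched.

**Step 4**
Reactants: 3 8-bromo-5,7,3′,4′-tetra-O-benzyl-(−)-epicatechin
Product: 7 8-bromo-4β-(2-ethoxyethoxy)-5,7,3′,4′-tetra-O-benzyl-(−)-epicatechin, via flavan-4-yl cation 6 (not isolated)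
Conditions: DDQ (2 equiv), EtOCH2CH2OH (5 equiv), 4 Å MS, CH2Cl2, rt
Reagents that add atoms: 2-ethoxyethanol (CCOCCO)
Why: DDQ benzylic C–H oxidation: hydride abstraction from C4 gives the A-ring-stabilised cation 6, which the alcohol traps on the β-face, trans to the axial 3-OH (the usual 4β outcome in the epicatechin series); any minor 4α-epimer is removed on silica, and this centre is ionised again in step 8.

**Step 5**
Reactants: 7 8-bromo-4β-(2-ethoxyethoxy)-5,7,3′,4′-tetra-O-benzyl-(−)-epicatechin; 4 3,4,5-tris(benzyloxy)benzoic acid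
Product: 8 C8-bromo-4β-(2-ethoxyethoxy)-hepta-O-benzyl-ECG
Conditions: 4 (2 equiv), DCC (2.2 equiv), DMAP (0.5 equiv), CH2Cl2, rt → 40 °C
Reagents that add atoms: none
Why: Steglich esterification of the free 3-OH; the non-acidic conditions leave the acid-labile benzylic 4-ether, the aryl bromide and the C2/C3/C4 centres untouched.

**Step 6**
Reactants: 5 C8-bromo-hepta-O-benzyl-ECG; 8 C8-bromo-4β-(2-ethoxyethoxy)-hepta-O-benzyl-ECG
Product: 10 dimeric ether [C8-bromo-hepta-O-benzyl-ECG]-(4β→6)-[C8-bromo-4β-(2-ethoxyethoxy)-hepta-O-benzyl-ECG], via acyloxonium cation 9 (not isolated)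
Conditions: 8 (2 equiv), DDQ (20 mol%), DTBMP (0.5 equiv), 0.1 M nBu4NPF6, CH2Cl2, 4 Å MS, rt; graphite felt (+)/Pt wire (−), undivided cell, constant current (~0.5 mA cm−2), 2.5–3 F mol−1; 5 added by syringe pump over 8 h
Reagents that add atoms: none
Why: Proposed new method: anodically regenerated catalytic DDQ abstracts the axial C4 hydride of 5 (the reactivity used stoichiometrically in step 4), the cation closes onto the galloyl carbonyl to give 9, and 9 is opened at C4 from the β-face by C6 of 8 (C8 blocked by Br), setting the upper C4 centre 3,4-trans. 8 and product 10 should resist oxidation because their remaining C4–H bonds are equatorial and lie near the arene plane, and the low steady-state DDQ concentration favours the more hydridic CH2 of 5; slow addition keeps [5] low so 9 meets 8 rather than 5; DTBMP carries the two protons to the cathode (H2) and keeps the acid-labile ether of 8 intact. Closest known reactions: stoichiometric DDQ C4–H etherification of benzylated flavans, DDQ-mediated cross-dehydrogenative coupling with electrochemical quinone turnover, and Lewis-acid flavan-4-yl cation Friedel–Crafts coupling with C8-bromo-capped nucleophiles.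

**Step 7**
Reactants: 11 (+)-catechin
Product: 12 5,7,3′,4′-tetra-O-benzyl-(+)-catechin (3-OH free)
Conditions: BnBr (4.4 equiv), K2CO3 (5 equiv), DMF, Ar, 0 °C → rt
Reagents that add atoms: benzyl bromide (BrCc1ccccc1)
Why: Williamson O-benzylation; K2CO3 deprotonates only the four phenols, so the secondary 3-OH stays free and C2/C3 are untouched.

**Step 8**
Reactants: 10 dimeric ether; 12 5,7,3′,4′-tetra-O-benzyl-(+)-catechin
Product: 14 protected trimer (octadeca-O-benzyl-8,8′-dibromo derivative of the target), via dimeric acyloxonium cation 13 (not isolated)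
Conditions: 12 (3 equiv), TMSOTf (0.3 equiv), 4 Å MS, CH2Cl2, −78 → −40 °C; Et3N quench
Reagents that add atoms: none
Why: Lewis-acid Friedel–Crafts alkylation by an ionised flavan-4-yl ether; C8 of benzylated catechin is its most nucleophilic site, attack anti to the acyloxonium bridge of 13 sets the middle C4 centre 4β, and excess 12 outcompetes the deactivated C6 of the bromo-capped upper unit.

**Step 9**
Reactants: 14 protected trimer
Product: 15 target
Conditions: H2 (1 atm), 20% Pd(OH)2/C, Et3N (2.5 equiv), THF/MeOH/H2O (20:20:1), rt; Sephadex LH-20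
Reagents that add atoms: none
Why: Pd-catalysed hydrogenolysis removes all 18 benzyl ethers and both aryl bromides (hydrodehalogenation, Et3N takes up HBr) while the gallate esters, interflavan bonds and all stereocentres are unaffected.

## Compound list

1 | (−)-epicatechin, (2R,3R) | O[C@@H]1Cc2c(O)cc(O)cc2O[C@@H]1c1ccc(O)c(O)c1 | starting material

2 | 5,7,3′,4′-tetra-O-benzyl-(−)-epicatechin, (2R,3R), 3-OH free | O[C@@H]1Cc2c(OCc3ccccc3)cc(OCc3ccccc3)cc2O[C@@H]1c1ccc(OCc2ccccc2)c(OCc2ccccc2)c1 | intermediate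

3 | 8-bromo-5,7,3′,4′-tetra-O-benzyl-(−)-epicatechin, (2R,3R), 3-OH free | O[C@@H]1Cc2c(OCc3ccccc3)cc(OCc3ccccc3)c(Br)c2O[C@@H]1c1ccc(OCc2ccccc2)c(OCc2ccccc2)c1 | intermediate

4 | 3,4,5-tris(benzyloxy)benzoic acid | OC(=O)c1cc(OCc2ccccc2)c(OCc2ccccc2)c(OCc2ccccc2)c1 | starting material

5 | C8-bromo-hepta-O-benzyl-ECG: 8-bromo-5,7,3′,4′-tetra-O-benzyl-(−)-epicatechin 3-O-(3,4,5-tri-O-benzylgallate), (2R,3R) | O=C(O[C@@H]1Cc2c(OCc3ccccc3)cc(OCc3ccccc3)c(Br)c2O[C@@H]1c1ccc(OCc2ccccc2)c(OCc2ccccc2)c1)c1cc(OCc2ccccc2)c(OCc2ccccc2)c(OCc2ccccc2)c1 | intermediate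

6 | flavan-4-yl cation from 3: 8-bromo-tetra-O-benzylepicatechin with C4 as a benzylic carbocation, 3-OH free (counter-ion DDQH−) | O[C@@H]1[CH+]c2c(OCc3ccccc3)cc(OCc3ccccc3)c(Br)c2O[C@@H]1c1ccc(OCc2ccccc2)c(OCc2ccccc2)c1 | intermediate

7 | 8-bromo-4β-(2-ethoxyethoxy)-5,7,3′,4′-tetra-O-benzyl-(−)-epicatechin (2,3-cis, 3,4-trans), 3-OH free | O[C@@H]1[C@@H](OCCOCC)c2c(OCc3ccccc3)cc(OCc3ccccc3)c(Br)c2O[C@@H]1c1ccc(OCc2ccccc2)c(OCc2ccccc2)c1 | intermediate

8 | C8-bromo-4β-(2-ethoxyethoxy)-hepta-O-benzyl-ECG (2,3-cis, 3,4-trans) | O=C(O[C@@H]1[C@@H](OCCOCC)c2c(OCc3ccccc3)cc(OCc3ccccc3)c(Br)c2O[C@@H]1c1ccc(OCc2ccccc2)c(OCc2ccccc2)c1)c1cc(OCc2ccccc2)c(OCc2ccccc2)c(OCc2ccccc2)c1 | intermediate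

9 | acyloxonium cation from 5: cis-3,4-fused 2-(3,4,5-tribenzyloxyphenyl)-1,3-dioxolan-2-ylium, both ring oxygens on the α-face (counter-ion DDQH− or PF6−) | [O+]1=C(c2cc(OCc3ccccc3)c(OCc3ccccc3)c(OCc3ccccc3)c2)O[C@@H]2[C@H]1c1c(OCc3ccccc3)cc(OCc3ccccc3)c(Br)c1O[C@@H]2c1ccc(OCc2ccccc2)c(OCc2ccccc2)c1 | intermediate

10 | dimeric ether: upper C8-bromo-hepta-O-benzyl-ECG joined 4β→6 to lower C8-bromo-4β-(2-ethoxyethoxy)-hepta-O-benzyl-ECG | O=C(O[C@@H]1[C@@H](c2c(OCc3ccccc3)c(Br)c3c(c2OCc4ccccc4)[C@H](OCCOCC)[C@@H](OC(=O)c2cc(OCc4ccccc4)c(OCc4ccccc4)c(OCc4ccccc4)c2)[C@@H](c2ccc(OCc4ccccc4)c(OCc4ccccc4)c2)O3)c2c(OCc3ccccc3)cc(OCc3ccccc3)c(Br)c2O[C@@H]1c1ccc(OCc2ccccc2)c(OCc2ccccc2)c1)c1cc(OCc2ccccc2)c(OCc2ccccc2)c(OCc2ccccc2)c1 | intermediate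

11 | (+)-catechin, (2R,3S) | O[C@H]1Cc2c(O)cc(O)cc2O[C@@H]1c1ccc(O)c(O)c1 | starting material

12 | 5,7,3′,4′-tetra-O-benzyl-(+)-catechin, (2R,3S), 3-OH free | O[C@H]1Cc2c(OCc3ccccc3)cc(OCc3ccccc3)cc2O[C@@H]1c1ccc(OCc2ccccc2)c(OCc2ccccc2)c1 | intermediate

13 | dimeric acyloxonium cation: 10 after loss of the ethoxyethoxy group, middle unit bridged C3–O–C(Ar)=O+–C4 on the α-face (triflate counter-ion) | O=C(O[C@@H]1[C@@H](c2c(OCc3ccccc3)c(Br)c3c(c2OCc4ccccc4)[C@H]5[O+]=C(c2cc(OCc4ccccc4)c(OCc4ccccc4)c(OCc4ccccc4)c2)O[C@H]5[C@@H](c2ccc(OCc4ccccc4)c(OCc4ccccc4)c2)O3)c2c(OCc3ccccc3)cc(OCc3ccccc3)c(Br)c2O[C@@H]1c1ccc(OCc2ccccc2)c(OCc2ccccc2)c1)c1cc(OCc2ccccc2)c(OCc2ccccc2)c(OCc2ccccc2)c1 | intermediate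

14 | protected trimer: octadeca-O-benzyl-8,8′-dibromo derivative of the target (Br at C8 of upper and middle units, catechin 3-OH free) | O=C(O[C@@H]1[C@@H](c2c(OCc3ccccc3)c(Br)c3c(c2OCc4ccccc4)[C@H](c2c(OCc5ccccc5)cc(OCc5ccccc5)c4c2O[C@H](c2ccc(OCc5ccccc5)c(OCc5ccccc5)c2)[C@@H](O)C4)[C@@H](OC(=O)c2cc(OCc4ccccc4)c(OCc4ccccc4)c(OCc4ccccc4)c2)[C@@H](c2ccc(OCc4ccccc4)c(OCc4ccccc4)c2)O3)c2c(OCc3ccccc3)cc(OCc3ccccc3)c(Br)c2O[C@@H]1c1ccc(OCc2ccccc2)c(OCc2ccccc2)c1)c1cc(OCc2ccccc2)c(OCc2ccccc2)c(OCc2ccccc2)c1 | intermediate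

15 | target (upper and middle units 2R,3R with 4β links; lower unit 2R,3S) | O=C(O[C@@H]1[C@@H](c2c(O)cc3c(c2O)[C@H](c2c(O)cc(O)c4c2O[C@H](c2ccc(O)c(O)c2)[C@@H](O)C4)[C@@H](OC(=O)c2cc(O)c(O)c(O)c2)[C@@H](c2ccc(O)c(O)c2)O3)c2c(O)cc(O)cc2O[C@@H]1c1ccc(O)c(O)c1)c1cc(O)c(O)c(O)c1 | target

## Step count and risks

Total steps: 9. Longest linear sequence: 7 (steps 1, 2, 4, 5, 6, 8, 9).

**Step 6 (new electrochemical C4–H/C6–H coupling).** Risks are homocoupling of 5, incomplete DDQ turnover, over-oxidation at the C4 ether of 8 and ionisation of that ether. The fallback uses known orthogonal hard/soft activation; it sets out from 8 and returns at 14, bypassing 10. Ether 8 is exchanged with 2,6-dimethylbenzenethiol and BF3·OEt2 (CH2Cl2, −78 °C) to give C8-bromo-4β-(2,6-dimethylphenylthio)-hepta-O-benzyl-ECG F1. F1 (2.5 equiv) is then alkylated at C6 by a second portion of 8, added slowly with BF3·OEt2 at −78 → −40 °C; this hard Lewis acid ionises the 4-alkoxy group and leaves the thioether alone, giving the 4β→6 dimeric thioether F2. AgOTf (CH2Cl2, 4 Å MS, −40 → 0 °C) then activates F2 in the presence of 12 (3 equiv) to give 14.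

**Step 8 (alkylation of 12 by the hindered dimeric electrophile 10).** Risks are sluggish ionisation, self-condensation and acidolysis of the first interflavan bond. The fallback reverses the order of bond formation; it sets out from 8 and 12 and returns at 15. Monomeric 8 and 12 (3 equiv) are coupled with TMSOTf at −78 °C to give the 4β→8 dimer C8-bromo-hepta-O-benzyl-ECG-(4β→8)-tetra-O-benzylcatechin F3. NBS (1 equiv, CH2Cl2, −78 → −20 °C) brominates the more electron-rich catechin C6 to give the dibromo dimer F4, whose only free A-ring position is C6 of the ECG unit. Slow addition of 8 to F4 (1.5 equiv) with TMSOTf attaches the upper unit there to give the tribromo protected trimer F5, and hydrogenolysis as in step 9 (three C–Br, 18 OBn) gives 15.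

**Step 9 (global hydrogenolysis of 18 benzyl ethers and two aryl bromides).** Risks are catalyst poisoning by bromide, incomplete debenzylation and base- or HBr-induced damage to the free polyphenol. The fallback separates the two reductions; it sets out from 14 and returns at 15. Radical hydrodebromination of 14 (Bu3SnH, AIBN, toluene, 90 °C) gives the bromine-free octadeca-O-benzyl trimer F6, which is hydrogenolysed over Pd(OH)2/C in THF/MeOH/H2O without base to give 15.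

## Further compounds

F1 | step 6 | C8-bromo-4β-(2,6-dimethylphenylthio)-hepta-O-benzyl-ECG | O=C(O[C@@H]1[C@@H](Sc2c(C)cccc2C)c2c(OCc3ccccc3)cc(OCc3ccccc3)c(Br)c2O[C@@H]1c1ccc(OCc2ccccc2)c(OCc2ccccc2)c1)c1cc(OCc2ccccc2)c(OCc2ccccc2)c(OCc2ccccc2)c1

F2 | step 6 | dimeric thioether: upper C8-bromo-hepta-O-benzyl-ECG joined 4β→6 to lower C8-bromo-4β-(2,6-dimethylphenylthio)-hepta-O-benzyl-ECG | O=C(O[C@@H]1[C@@H](c2c(OCc3ccccc3)c(Br)c3c(c2OCc4ccccc4)[C@H](Sc2c(C)cccc2C)[C@@H](OC(=O)c2cc(OCc4ccccc4)c(OCc4ccccc4)c(OCc4ccccc4)c2)[C@@H](c2ccc(OCc4ccccc4)c(OCc4ccccc4)c2)O3)c2c(OCc3ccccc3)cc(OCc3ccccc3)c(Br)c2O[C@@H]1c1ccc(OCc2ccccc2)c(OCc2ccccc2)c1)c1cc(OCc2ccccc2)c(OCc2ccccc2)c(OCc2ccccc2)c1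

F3 | step 8 | C8-bromo-hepta-O-benzyl-ECG-(4β→8)-tetra-O-benzyl-(+)-catechin | O=C(O[C@@H]1[C@@H](c2c(OCc3ccccc3)cc(OCc3ccccc3)c3c2O[C@H](c2ccc(OCc4ccccc4)c(OCc4ccccc4)c2)[C@@H](O)C3)c2c(OCc3ccccc3)cc(OCc3ccccc3)c(Br)c2O[C@@H]1c1ccc(OCc2ccccc2)c(OCc2ccccc2)c1)c1cc(OCc2ccccc2)c(OCc2ccccc2)c(OCc2ccccc2)c1

F4 | step 8 | F3 with an additional bromine at C6 of the catechin unit | O=C(O[C@@H]1[C@@H](c2c(OCc3ccccc3)c(Br)c(OCc3ccccc3)c3c2O[C@H](c2ccc(OCc4ccccc4)c(OCc4ccccc4)c2)[C@@H](O)C3)c2c(OCc3ccccc3)cc(OCc3ccccc3)c(Br)c2O[C@@H]1c1ccc(OCc2ccccc2)c(OCc2ccccc2)c1)c1cc(OCc2ccccc2)c(OCc2ccccc2)c(OCc2ccccc2)c1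

F5 | step 8 | tribromo protected trimer: 14 with an additional bromine at C6 of the catechin unit | O=C(O[C@@H]1[C@@H](c2c(OCc3ccccc3)c(Br)c3c(c2OCc4ccccc4)[C@H](c2c(OCc5ccccc5)c(Br)c(OCc5ccccc5)c4c2O[C@H](c2ccc(OCc5ccccc5)c(OCc5ccccc5)c2)[C@@H](O)C4)[C@@H](OC(=O)c2cc(OCc4ccccc4)c(OCc4ccccc4)c(OCc4ccccc4)c2)[C@@H](c2ccc(OCc4ccccc4)c(OCc4ccccc4)c2)O3)c2c(OCc3ccccc3)cc(OCc3ccccc3)c(Br)c2O[C@@H]1c1ccc(OCc2ccccc2)c(OCc2ccccc2)c1)c1cc(OCc2ccccc2)c(OCc2ccccc2)c(OCc2ccccc2)c1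

F6 | step 9 | bromine-free octadeca-O-benzyl derivative of the target | O=C(O[C@@H]1[C@@H](c2c(OCc3ccccc3)cc3c(c2OCc4ccccc4)[C@H](c2c(OCc5ccccc5)cc(OCc5ccccc5)c4c2O[C@H](c2ccc(OCc5ccccc5)c(OCc5ccccc5)c2)[C@@H](O)C4)[C@@H](OC(=O)c2cc(OCc4ccccc4)c(OCc4ccccc4)c(OCc4ccccc4)c2)[C@@H](c2ccc(OCc4ccccc4)c(OCc4ccccc4)c2)O3)c2c(OCc3ccccc3)cc(OCc3ccccc3)cc2O[C@@H]1c1ccc(OCc2ccccc2)c(OCc2ccccc2)c1)c1cc(OCc2ccccc2)c(OCc2ccccc2)c(OCc2ccccc2)c1
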